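**Retrosynthetic overview**
1. Target 26 ⇒ alkannin 24 + 3-methylbut-2-enoic acid 25 (Steglich esterification of the side-chain OH only); 24 ⇒ tris-silyl ether 23 (fluoride).
2. Quinone 23 ⇒ 2-alkynyl-2-hydroxybenzocyclobutenone 20 by a Moore ring expansion: the four-membered ring opens at its CO–C(OH) bond (a bond that is not in the target) and the quinone ring closes between the ketene carbon (future C1=O) and the alkyne carbon carrying the side chain (future C2).
3. 20 ⇒ symmetrical 3,6-bis(triisopropylsilyloxy)benzocyclobutene-1,2-dione 9 + the lithium acetylide of (S)-silyl ether 18; 18 ⇒ ynone 15 (Noyori transfer hydrogenation sets the only stereocentre); 9 ⇒ aryne [2+2] of 1 with ketene acetal 2.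
4. Enabling feature: in the quinone ring the carbonyl carbons C1 and C4 are bonded to the adjacent benzo carbons C8a and C4a, so C1–C8a–C4a–C4 can be folded into a benzocyclobutenedione, while C2(side chain)=C3(H) is a terminal alkyne in disguise; C3 carries only the hydrogen that the carbinol OH gives up, and the two equivalent peri-oxygens (C5, C8) make the dione symmetrical.
5. Ring order: benzene ring (bought) → four-membered ring (step 1) → quinone ring (step 12).

Key step: step 12

Remark: the target is one tautomer of a naphthazarin (the tautomers interconvert rapidly, so only one compound exists); the peri-oxygens are carried as fluoride-labile triisopropylsilyl ethers because aryl methyl ethers are hard to cleave next to this side chain, and 1, 2, 10, 13 and 25 are taken as commercial.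

**Step 1**
Reactants: 1 2-bromo-1,4-dimethoxybenzene; 2 1,1-dimethoxyethene
Product: 5 3,6-dimethoxybenzocyclobuten-1(2H)-one, via 3,6-dimethoxybenzyne 3 (not isolated), via benzocyclobutenone dimethyl acetal 4 (not isolated)
Conditions: NaNH2 (2.5 equiv), 2 (2 equiv), THF, reflux; then 1 M HCl, THF–H2O, rt
Reagents that add atoms: water, O
Why: NaNH2 converts 1 by ortho-deprotonation and loss of bromide into the symmetrical aryne 3, which the electron-rich ketene acetal 2 traps in a regiochemically unambiguous [2+2] cycloaddition (aryne–ketene acetal cycloaddition), and mild acid hydrolysis of acetal 4 frees the ketone.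

**Step 2**
Reactants: 5 3,6-dimethoxybenzocyclobuten-1(2H)-one
Product: 6 2,2-dibromo-3,6-dimethoxybenzocyclobuten-1(2H)-one
Conditions: NBS (2.2 equiv), dibenzoyl peroxide (cat.), CCl4, reflux
Reagents that add atoms: N-bromosuccinimide, O=C1CCC(=O)N1Br
Why: Wohl–Ziegler bromination, in which the CH2 group is both benzylic and alpha to the carbonyl so the radical chain should replace both hydrogens there, while the non-polar medium disfavours ionic bromination of the ring.

**Step 3**
Reactants: 6 2,2-dibromo-3,6-dimethoxybenzocyclobuten-1(2H)-one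
Product: 7 3,6-dimethoxybenzocyclobutene-1,2-dione
Conditions: CF3CO2Ag (2.2 equiv), MeCN–H2O, 60 °C
Reagents that add atoms: water, O
Why: Silver-assisted hydrolysis of a gem-dibromide, in which Ag+ removes bromide from the benzylic carbon (the cation is supported by the ortho methoxy group) and water captures it twice to give C=O; the strained 1,2-dione tolerates the acid that is released.

**Step 4**
Reactants: 7 3,6-dimethoxybenzocyclobutene-1,2-dione
Product: 8 3,6-dihydroxybenzocyclobutene-1,2-dione
Conditions: BBr3 (2.5 equiv), CH2Cl2, –78 → 0 °C; then H2O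
Reagents that add atoms: none
Why: Lewis-acid cleavage of aryl methyl ethers, helped by chelation of boron between each methoxy oxygen and its neighbouring carbonyl oxygen before bromide attacks the methyl group (SN2); the acid-stable four-membered dione should survive, and the harsh deprotection is thereby moved to a stage without a sensitive side chain.

**Step 5**
Reactants: 8 3,6-dihydroxybenzocyclobutene-1,2-dione
Product: 9 3,6-bis(triisopropylsilyloxy)benzocyclobutene-1,2-dione
Conditions: i-Pr3SiOTf (2.4 equiv), 2,6-lutidine (3 equiv), CH2Cl2, –78 → 0 °C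
Reagents that add atoms: triisopropylsilyl trifluoromethanesulfonate, CC(C)[Si](OS(=O)(=O)C(F)(F)F)(C(C)C)C(C)C
Why: O-silylation of phenols with a silyl triflate and a hindered, non-nucleophilic base, which avoids nucleophilic attack on the strained dione; the bulky silyl groups are inert to an acetylide, slow to migrate from oxygen to oxygen and removable with fluoride.

**Step 6**
Reactants: 10 4-methylpent-3-enoic acid
Product: 12 N-methoxy-N,4-dimethylpent-3-enamide, via 1-(4-methylpent-3-enoyl)imidazole 11 (not isolated)
Conditions: 1,1'-carbonyldiimidazole, CH2Cl2, 0 °C → rt; then MeNH(OMe)·HCl, rt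
Reagents that add atoms: N,O-dimethylhydroxylamine hydrochloride, CNOC.Cl
Why: Acid activation as the acyl imidazole followed by aminolysis (Weinreb amide formation) under nearly neutral conditions that should not move the beta,gamma double bond into conjugation.

**Step 7**
Reactants: 12 N-methoxy-N,4-dimethylpent-3-enamide; 13 ethynyltrimethylsilane
Product: 15 6-methyl-1-(trimethylsilyl)hept-5-en-1-yn-3-one, via lithium (trimethylsilyl)acetylide 14 (not isolated)
Conditions: 13, n-BuLi, THF, –78 °C; then 12, –78 → –20 °C; AcOH, –78 °C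
Reagents that add atoms: none
Why: Weinreb ketone synthesis, in which the acetylide adds once to give a chelated tetrahedral intermediate that collapses to the ynone only on the cold acidic quench, and the C-silyl group blocks conjugate addition of the released amine.

**Step 8**
Reactants: 15 6-methyl-1-(trimethylsilyl)hept-5-en-1-yn-3-one
Product: 16 (S)-6-methyl-1-(trimethylsilyl)hept-5-en-1-yn-3-ol
Conditions: Ru[(S,S)-TsNCH(Ph)CH(Ph)NH](p-cymene) (1 mol %), i-PrOH, rt
Reagents that add atoms: none
Why: Noyori asymmetric transfer hydrogenation of an alkynyl ketone, in which the alkynyl group takes the place of the aryl group of aryl ketones in the six-membered Ru–H/N–H transition state, so the (S,S)-catalyst is expected to deliver hydride to the face that gives the (S)-carbinol (to be confirmed by Mosher ester analysis, with the (R,R)-catalyst used if the sense is opposite), and the base-free conditions should leave the skipped enone unisomerised.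

**Step 9**
Reactants: 16 (S)-6-methyl-1-(trimethylsilyl)hept-5-en-1-yn-3-ol
Product: 17 (S)-3-(tert-butyldimethylsilyloxy)-6-methyl-1-(trimethylsilyl)hept-5-en-1-yne
Conditions: t-BuMe2SiCl, imidazole, DMF, rt
Reagents that add atoms: tert-butyldimethylsilyl chloride, CC(C)(C)[Si](C)(C)Cl
Why: Standard imidazole-promoted silylation of a secondary alcohol, in which the stereocentre is not involved.

**Step 10**
Reactants: 17 (S)-3-(tert-butyldimethylsilyloxy)-6-methyl-1-(trimethylsilyl)hept-5-en-1-yne
Product: 18 (S)-3-(tert-butyldimethylsilyloxy)-6-methylhept-5-en-1-yne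
Conditions: K2CO3 (cat.), MeOH, 0 °C → rt
Reagents that add atoms: none
Why: Methoxide-mediated protodesilylation cleaves only the C(sp)–Si bond and leaves the hindered O–Si ether and the stereocentre untouched.

**Step 11**
Reactants: 18 (S)-3-(tert-butyldimethylsilyloxy)-6-methylhept-5-en-1-yne; 9 3,6-bis(triisopropylsilyloxy)benzocyclobutene-1,2-dione
Product: 20 2-[(3S)-3-(tert-butyldimethylsilyloxy)-6-methylhept-5-en-1-yn-1-yl]-2-hydroxy-3,6-bis(triisopropylsilyloxy)benzocyclobuten-1(2H)-one (both C2 epimers), via lithium (S)-3-(tert-butyldimethylsilyloxy)-6-methylhept-5-en-1-yn-1-ide 19 (not isolated)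
Conditions: 18, n-BuLi, THF, –78 °C; then added to 9 (1.2 equiv), THF, –78 °C; AcOH, –78 °C
Reagents that add atoms: none
Why: 1,2-Addition of a lithium acetylide to one of the two equivalent carbonyl groups of the strained 1,2-dione, where inverse addition and a cold quench should limit double addition, silyl transfer and opening of the alkoxide; the new carbinol centre forms as an epimer mixture, which is of no consequence because it becomes a carbonyl carbon in step 12.

**Step 12**
Reactants: 20 2-[(3S)-3-(tert-butyldimethylsilyloxy)-6-methylhept-5-en-1-yn-1-yl]-2-hydroxy-3,6-bis(triisopropylsilyloxy)benzocyclobuten-1(2H)-one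
Product: 23 2-[(1S)-1-(tert-butyldimethylsilyloxy)-4-methylpent-3-en-1-yl]-5,8-bis(triisopropylsilyloxy)naphthalene-1,4-dione, via o-quinoid alkynyl vinylketene 21 (not isolated), via naphthalene-1-oxyl-3-yl diradical 22 (not isolated)
Conditions: degassed p-xylene (0.01 M), 138 °C, argon
Reagents that add atoms: none
Why: Heating should open the four-membered ring of 20 by conrotatory 4π electrocyclic cleavage of its C(=O)–C(OH) bond to the o-quinoid vinylketene 21; the ketene carbon then bonds to the distal alkyne carbon (the one carrying the silyloxyalkyl chain), which closes the six-membered ring in a 6-endo-dig sense, restores the benzene ring and gives diradical 22, and transfer of the hydroxyl hydrogen to the C3 sigma-radical gives the 1,4-quinone directly at the right oxidation level. The closest known reaction type is the Moore rearrangement of 4-alkynyl-4-hydroxycyclobutenones to 1,4-quinones, here run on a benzo-fused cyclobutenone so that a naphthoquinone results. No stereocentre is formed: the carbinol centre of 20 becomes the C4 carbonyl carbon, so both epimers converge, and the (S) centre is a spectator outside the reacting pi-system. The step needs inward rotation of the alkynyl group, secured by the strong preference of the hydroxyl donor for outward rotation (where it can also hydrogen-bond to the neighbouring aryl ether oxygen). It needs 6-endo over 5-exo closure, favoured by an alkyl-type alkyne substituent that does not stabilise a vinyl radical and by the aromatic stabilisation of 22. The position of the side chain next to the ketene-derived carbonyl with hydrogen at C3 is fixed by connectivity, and high dilution with exclusion of oxygen should suppress intermolecular hydrogen abstraction by 22.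

**Step 13**
Reactants: 23 2-[(1S)-1-(tert-butyldimethylsilyloxy)-4-methylpent-3-en-1-yl]-5,8-bis(triisopropylsilyloxy)naphthalene-1,4-dione
Product: 24 alkannin (5,8-dihydroxy-2-[(1S)-1-hydroxy-4-methylpent-3-en-1-yl]naphthalene-1,4-dione)
Conditions: Bu4NF (3.3 equiv), AcOH (3.3 equiv), THF, 0 °C → rt
Reagents that add atoms: none
Why: Fluoride-driven cleavage of the two aryl silyl ethers and the alkyl silyl ether (Si–F bond formation), buffered with acetic acid so that the naphthazarin is not held as its phenolate; the carbinol C–O bond is not broken, so the (S) configuration is retained.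

**Step 14**
Reactants: 24 alkannin; 25 3-methylbut-2-enoic acid
Product: 26 alkannin beta,beta-dimethylacrylate ((1S)-1-(5,8-dihydroxy-1,4-dioxo-1,4-dihydronaphthalen-2-yl)-4-methylpent-3-en-1-yl 3-methylbut-2-enoate)
Conditions: DCC, DMAP (cat.), CH2Cl2, 0 °C → rt
Reagents that add atoms: none
Why: Steglich esterification, in which the peri-hydroxyl groups are locked in hydrogen bonds to the quinone carbonyls and are poor nucleophiles, so the DMAP-activated acyl group should go only to the secondary side-chain alcohol, with retention at the stereocentre.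

**Compound list**
1 | 2-bromo-1,4-dimethoxybenzene | COc1ccc(OC)c(Br)c1 | starting material
2 | 1,1-dimethoxyethene | C=C(OC)OC | starting material
3 | 3,6-dimethoxybenzyne (1,4-dimethoxy-2,3-didehydrobenzene) | COC1=CC=C(OC)C#C1 | intermediate
4 | 3,6-dimethoxybenzocyclobutenone dimethyl acetal (1,1,3,6-tetramethoxy-1,2-dihydrobenzocyclobutene) | COc1ccc(OC)c2c1CC2(OC)OC | intermediate
5 | 3,6-dimethoxybenzocyclobuten-1(2H)-one | COc1ccc(OC)c2c1CC2=O | intermediate
6 | 2,2-dibromo-3,6-dimethoxybenzocyclobuten-1(2H)-one | COc1ccc(OC)c2c1C(Br)(Br)C2=O | intermediate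
7 | 3,6-dimethoxybenzocyclobutene-1,2-dione | COc1ccc(OC)c2c1C(=O)C2=O | intermediate
8 | 3,6-dihydroxybenzocyclobutene-1,2-dione | Oc1ccc(O)c2c1C(=O)C2=O | intermediate
9 | 3,6-bis(triisopropylsilyloxy)benzocyclobutene-1,2-dione | CC(C)[Si](Oc1ccc(O[Si](C(C)C)(C(C)C)C(C)C)c2c1C(=O)C2=O)(C(C)C)C(C)C | intermediate
10 | 4-methylpent-3-enoic acid | CC(C)=CCC(=O)O | starting material
11 | 1-(4-methylpent-3-enoyl)imidazole | CC(C)=CCC(=O)n1ccnc1 | intermediate
12 | N-methoxy-N,4-dimethylpent-3-enamide | CC(C)=CCC(=O)N(C)OC | intermediate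
13 | ethynyltrimethylsilane | C#C[Si](C)(C)C | starting material
14 | lithium (trimethylsilyl)acetylide | [Li]C#C[Si](C)(C)C | intermediate
15 | 6-methyl-1-(trimethylsilyl)hept-5-en-1-yn-3-one | CC(C)=CCC(=O)C#C[Si](C)(C)C | intermediate
16 | (S)-6-methyl-1-(trimethylsilyl)hept-5-en-1-yn-3-ol | CC(C)=CC[C@H](O)C#C[Si](C)(C)C | intermediate
17 | (S)-3-(tert-butyldimethylsilyloxy)-6-methyl-1-(trimethylsilyl)hept-5-en-1-yne | CC(C)=CC[C@H](O[Si](C)(C)C(C)(C)C)C#C[Si](C)(C)C | intermediate
18 | (S)-3-(tert-butyldimethylsilyloxy)-6-methylhept-5-en-1-yne | CC(C)=CC[C@H](O[Si](C)(C)C(C)(C)C)C#C | intermediate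
19 | lithium (S)-3-(tert-butyldimethylsilyloxy)-6-methylhept-5-en-1-yn-1-ide | CC(C)=CC[C@H](O[Si](C)(C)C(C)(C)C)C#C[Li] | intermediate
20 | 2-[(3S)-3-(tert-butyldimethylsilyloxy)-6-methylhept-5-en-1-yn-1-yl]-2-hydroxy-3,6-bis(triisopropylsilyloxy)benzocyclobuten-1(2H)-one, mixture of epimers at the carbinol carbon | CC(C)=CC[C@H](O[Si](C)(C)C(C)(C)C)C#CC1(O)C(=O)c2c(O[Si](C(C)C)(C(C)C)C(C)C)ccc(O[Si](C(C)C)(C(C)C)C(C)C)c21 | intermediate
21 | o-quinoid vinylketene: 6-[(4S)-4-(tert-butyldimethylsilyloxy)-1-hydroxy-7-methyloct-6-en-2-yn-1-ylidene]-5-(oxomethylidene)-1,4-bis(triisopropylsilyloxy)cyclohexa-1,3-diene, hydroxyl outward and alkynyl inward | CC(C)=CC[C@H](O[Si](C)(C)C(C)(C)C)C#C/C(O)=C1/C(O[Si](C(C)C)(C(C)C)C(C)C)=CC=C(O[Si](C(C)C)(C(C)C)C(C)C)C1=C=O | intermediate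
22 | diradical: 2-[(1S)-1-(tert-butyldimethylsilyloxy)-4-methylpent-3-en-1-yl]-4-hydroxy-5,8-bis(triisopropylsilyloxy)naphthalen-3-yl-1-oxyl | CC(C)=CC[C@H](O[Si](C)(C)C(C)(C)C)c1[c]c(O)c2c(O[Si](C(C)C)(C(C)C)C(C)C)ccc(O[Si](C(C)C)(C(C)C)C(C)C)c2c1[O] | intermediate
23 | 2-[(1S)-1-(tert-butyldimethylsilyloxy)-4-methylpent-3-en-1-yl]-5,8-bis(triisopropylsilyloxy)naphthalene-1,4-dione | CC(C)=CC[C@H](O[Si](C)(C)C(C)(C)C)C1=CC(=O)c2c(O[Si](C(C)C)(C(C)C)C(C)C)ccc(O[Si](C(C)C)(C(C)C)C(C)C)c2C1=O | intermediate
24 | alkannin, 5,8-dihydroxy-2-[(1S)-1-hydroxy-4-methylpent-3-en-1-yl]naphthalene-1,4-dione | CC(C)=CC[C@H](O)C1=CC(=O)c2c(O)ccc(O)c2C1=O | intermediate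
25 | 3-methylbut-2-enoic acid | CC(C)=CC(=O)O | starting material
26 | alkannin beta,beta-dimethylacrylate | CC(C)=CC[C@H](OC(=O)C=C(C)C)C1=CC(=O)c2c(O)ccc(O)c2C1=O | target

**Totals**
Total step count: 14. Longest linear sequence: 9 steps (steps 1–5 and 11–14; the alkyne branch, steps 6–10 and 11–14, is equally long).

**Steps most likely to fail**

Step 12. The ketene may be diverted to 5-exo closure (an alkylidene-indanedione), the diradical may abstract hydrogen from the side chain or the solvent, or ring opening may be incomplete at a temperature the silyl ethers tolerate. The fallback builds the quinone ring by metal-mediated alkyne insertion instead of by rearrangement; it sets out from dione 9 (with alkyne 18) and comes back at 23. Dione 9 is treated with ClCo(PPh3)3 in chlorobenzene at rt, where monovalent cobalt should insert into the CO–CO bond of the four-membered ring to give chlorobis(triphenylphosphine)[3,6-bis(triisopropylsilyloxy)phthaloyl]cobalt F1, a metallacycle of trivalent cobalt. F1 is then activated with AgBF4 in MeCN and allowed to take up alkyne 18 at rt → 80 °C (alkyne insertion, then reductive elimination), which should give quinone 23. Because 9 is symmetrical, the orientation of the alkyne does not matter.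

Step 11. A triisopropylsilyl group may move from the neighbouring aryl oxygen to the new tertiary alkoxide, the flanking silyloxy groups may shield the carbonyl, or a second acetylide may add. The fallback keeps the methyl ethers and changes the end game to an oxidative deprotection; it sets out from dione 7 (with alkyne 18) and comes back at 26. Acetylide 19 is added to 7 at –78 °C to give 2-[(3S)-3-(tert-butyldimethylsilyloxy)-6-methylhept-5-en-1-yn-1-yl]-2-hydroxy-3,6-dimethoxybenzocyclobuten-1(2H)-one F2. Thermolysis as in step 12 should give 2-[(1S)-1-(tert-butyldimethylsilyloxy)-4-methylpent-3-en-1-yl]-5,8-dimethoxynaphthalene-1,4-dione F3. Bu4NF/AcOH then frees alkannin 5,8-dimethyl ether F4, and DCC/DMAP with 25 gives alkannin 5,8-dimethyl ether beta,beta-dimethylacrylate F5. Oxidative demethylation with AgO and 6 M HNO3 in dioxane should give the naphthalene-1,4,5,8-tetraone F6, which is reduced in the work-up with aqueous Na2S2O4 to 26.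

Step 4. The Lewis acid may open the strained dione, or only one ether may be cleaved. The fallback exchanges the protecting groups on the robust monoketone before the 1,2-dione exists; it sets out from 5 and comes back at 9. Ketone 5 is demethylated with BBr3 in CH2Cl2 to 3,6-dihydroxybenzocyclobuten-1(2H)-one F7, which is silylated with i-Pr3SiCl/imidazole in DMF to 3,6-bis(triisopropylsilyloxy)benzocyclobuten-1(2H)-one F8. F8 is dibrominated with NBS/dibenzoyl peroxide to 2,2-dibromo-3,6-bis(triisopropylsilyloxy)benzocyclobuten-1(2H)-one F9, and hydrolysis with CF3CO2Ag in aqueous MeCN should give 9.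

**Further compounds**
F1 | step 12 | chlorobis(triphenylphosphine)[3,6-bis(triisopropylsilyloxy)phthaloyl]cobalt (metallacycle of trivalent cobalt) | O=C1c2c(O[Si](C(C)C)(C(C)C)C(C)C)ccc(O[Si](C(C)C)(C(C)C)C(C)C)c2C(=O)[Co-2]1(Cl)([P+](c1ccccc1)(c1ccccc1)c1ccccc1)[P+](c1ccccc1)(c1ccccc1)c1ccccc1
F2 | step 11 | 2-[(3S)-3-(tert-butyldimethylsilyloxy)-6-methylhept-5-en-1-yn-1-yl]-2-hydroxy-3,6-dimethoxybenzocyclobuten-1(2H)-one, mixture of epimers at the carbinol carbon | CC(C)=CC[C@H](O[Si](C)(C)C(C)(C)C)C#CC1(O)C(=O)c2c(OC)ccc(OC)c21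
F3 | step 11 | 2-[(1S)-1-(tert-butyldimethylsilyloxy)-4-methylpent-3-en-1-yl]-5,8-dimethoxynaphthalene-1,4-dione | CC(C)=CC[C@H](O[Si](C)(C)C(C)(C)C)C1=CC(=O)c2c(OC)ccc(OC)c2C1=O
F4 | step 11 | alkannin 5,8-dimethyl ether, 2-[(1S)-1-hydroxy-4-methylpent-3-en-1-yl]-5,8-dimethoxynaphthalene-1,4-dione | CC(C)=CC[C@H](O)C1=CC(=O)c2c(OC)ccc(OC)c2C1=O
F5 | step 11 | alkannin 5,8-dimethyl ether beta,beta-dimethylacrylate | CC(C)=CC[C@H](OC(=O)C=C(C)C)C1=CC(=O)c2c(OC)ccc(OC)c2C1=O
F6 | step 11 | (1S)-4-methyl-1-(1,4,5,8-tetraoxo-1,4,5,8-tetrahydronaphthalen-2-yl)pent-3-en-1-yl 3-methylbut-2-enoate | CC(C)=CC[C@H](OC(=O)C=C(C)C)C1=CC(=O)C2=C(C1=O)C(=O)C=CC2=O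
F7 | step 4 | 3,6-dihydroxybenzocyclobuten-1(2H)-one | Oc1ccc(O)c2c1CC2=O
F8 | step 4 | 3,6-bis(triisopropylsilyloxy)benzocyclobuten-1(2H)-one | CC(C)[Si](Oc1ccc(O[Si](C(C)C)(C(C)C)C(C)C)c2c1CC2=O)(C(C)C)C(C)C
F9 | step 4 | 2,2-dibromo-3,6-bis(triisopropylsilyloxy)benzocyclobuten-1(2H)-one | CC(C)[Si](Oc1ccc(O[Si](C(C)C)(C(C)C)C(C)C)c2c1C(Br)(Br)C2=O)(C(C)C)C(C)C
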